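**Strategy**

Rings are lettered A–F along the chain. In rings B, D and F the C4 hydroxyl lies between the oxygenated C3 and C5 and para to C1, whose ether oxygen comes from ring A, C or E. Each of these three C4–O bonds is disconnected to a formyl carbon: the formyl group first activates C1 for fluoride displacement and is then exchanged for oxygen. A single buffered peracid oxidation of the hexamer trialdehyde (formyl at C4 of B, D and F; thirteen methyl ethers) followed by formate cleavage delivers all three hydroxyls at once. Boron tribromide then frees the sixteen phenols.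

Key step: step 11

**Remarks on the chemistry**

- Locants: in rings B and D, C1 carries the ether oxygen from the preceding ring and C6 the ether oxygen to the next ring. In rings C and E, C1 carries the oxygen from the preceding ring and C4 the oxygen to the next ring.
- The target has no stereocentre and is achiral, so no configuration has to be set or preserved.
- C6 of rings B and D is meta to the formyl carbon and cannot be etherified by substitution of fluoride. A 3-hydroxy derivative of the fluoroaldehyde (4) is therefore made, and its C–O–aryl bond is formed by copper-mediated coupling before the fluoride is displaced. The resulting two-ring fluoride 10 is used twice.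
- Compounds 1, 5 and 11 are assumed to be purchased. All steps involving electron-rich phenoxides or free polyphenols are run under argon with degassed solvents.

**Route**

Step 1
Reactants: 1 4-fluoro-2,6-dimethoxybenzaldehyde
Product: 2 3-bromo-4-fluoro-2,6-dimethoxybenzaldehyde
Conditions: NBS (1.05 equiv), MeCN, rt
Reagents that add atoms: N-bromosuccinimide, O=C1CCC(=O)N1Br
Why: Electrophilic aromatic bromination; C3 and C5 are equivalent by symmetry and each is ortho to one methoxy group and para to the other, so a single monobromide should form and the first bromine slows a second substitution.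

Step 2
Reactants: 2 3-bromo-4-fluoro-2,6-dimethoxybenzaldehyde
Product: 4 4-fluoro-3-hydroxy-2,6-dimethoxybenzaldehyde, via pinacol boronate 3 (not isolated)
Conditions: B2pin2, KOAc, Pd(dppf)Cl2 (cat.), dioxane, 90 °C; then 30% H2O2, aq. NaHCO3, THF, 0 °C
Reagents that add atoms: hydrogen peroxide, OO (phenol oxygen of 4); bis(pinacolato)diboron, CC1(C)OB(OC1(C)C)B1OC(C)(C)C(C)(C)O1 (boron of intermediate 3 only)
Why: Miyaura borylation followed by oxidative C–B to C–O conversion; hydroperoxide attacks boron far faster than an aldehyde that has no ortho or para hydroxyl, and the cold, weakly basic medium should leave the activated fluoride alone.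

Step 3
Reactants: 5 4-bromo-2,6-dimethoxyphenol
Product: 6 5-bromo-1,3-dimethoxy-2-(prop-2-en-1-yloxy)benzene
Conditions: allyl bromide, K2CO3, acetone, reflux
Reagents that add atoms: allyl bromide, C=CCBr
Why: Williamson ether synthesis; the phenoxide is alkylated on oxygen by the reactive primary allylic bromide.

Step 4
Reactants: 6 5-bromo-1,3-dimethoxy-2-(prop-2-en-1-yloxy)benzene
Product: 9 [3,5-dimethoxy-4-(prop-2-en-1-yloxy)phenyl]boronic acid, via aryllithium 7 (not isolated), via lithium aryltriisopropoxyborate 8 (not isolated)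
Conditions: n-BuLi, THF, −78 °C; B(OiPr)3, −78 °C to rt; 1 M HCl, 0 °C
Reagents that add atoms: triisopropyl borate, CC(C)OB(OC(C)C)OC(C)C (boron); water, O (the two hydroxyl oxygens); n-butyllithium, [Li]CCCC (lithium of intermediates 7 and 8 only)
Why: Bromine–lithium exchange, borate trapping and hydrolysis is the standard arylboronic acid synthesis; exchange at −78 °C is much faster than any attack on the allyl ether, which sits para to the metalated carbon.

Step 5
Reactants: 4 4-fluoro-3-hydroxy-2,6-dimethoxybenzaldehyde; 9 [3,5-dimethoxy-4-(prop-2-en-1-yloxy)phenyl]boronic acid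
Product: 10 3-[3,5-dimethoxy-4-(prop-2-en-1-yloxy)phenoxy]-4-fluoro-2,6-dimethoxybenzaldehyde
Conditions: 9 (2 equiv), Cu(OAc)2 (1 equiv), pyridine, 4 Å MS, CH2Cl2, air, rt
Reagents that add atoms: none
Why: Chan–Lam–Evans oxidative etherification; the boronic acid has no ortho substituent and the phenol is flanked only by fluorine and methoxy, and the room-temperature, weakly basic conditions should not touch the aldehyde or the activated fluoride.

Step 6
Reactants: 10 3-[3,5-dimethoxy-4-(prop-2-en-1-yloxy)phenoxy]-4-fluoro-2,6-dimethoxybenzaldehyde; 11 2,4,6-trimethoxyphenol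
Product: 12 trimer aldehyde allyl ether (rings A–B–C)
Conditions: Cs2CO3, DMSO, 100 °C, Ar
Reagents that add atoms: none
Why: Nucleophilic aromatic substitution by addition–elimination; the para formyl group stabilises the Meisenheimer adduct and fluoride is the only good leaving group on the ring.

Step 7
Reactants: 12 trimer aldehyde allyl ether
Product: 13 trimer aldehyde phenol (free hydroxyl at C4 of ring C)
Conditions: Pd(PPh3)4 (cat.), morpholine, THF, rt, Ar
Reagents that add atoms: none
Why: Tsuji–Trost-type deallylation; palladium(0) ionises the allyl aryl ether to a π-allyl complex that morpholine traps, under neutral conditions that spare the aldehyde, the methyl ethers and the diaryl ethers.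

Step 8
Reactants: 13 trimer aldehyde phenol; 10 3-[3,5-dimethoxy-4-(prop-2-en-1-yloxy)phenoxy]-4-fluoro-2,6-dimethoxybenzaldehyde
Product: 14 pentamer dialdehyde allyl ether (rings A–E)
Conditions: Cs2CO3, DMSO, 100 °C, Ar
Reagents that add atoms: none
Why: Nucleophilic aromatic substitution of the formyl-activated fluoride by the ring C phenoxide; fluoride leaves far more readily than any aryloxide already para to a formyl group, so the existing ethers should not exchange.

Step 9
Reactants: 14 pentamer dialdehyde allyl ether
Product: 15 pentamer dialdehyde phenol (free hydroxyl at C4 of ring E)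
Conditions: Pd(PPh3)4 (cat.), morpholine, THF, rt, Ar
Reagents that add atoms: none
Why: Tsuji–Trost-type deallylation as in step 7, with the same tolerance of aldehydes and ethers.

Step 10
Reactants: 15 pentamer dialdehyde phenol; 1 4-fluoro-2,6-dimethoxybenzaldehyde
Product: 16 hexamer trialdehyde (formyl at C4 of rings B, D and F; thirteen methyl ethers)
Conditions: 1 (1.5 equiv), Cs2CO3, DMSO, 80 °C, Ar
Reagents that add atoms: none
Why: Nucleophilic aromatic substitution on the least hindered fluoride of the route, whose reacting carbon has two hydrogen neighbours and a para formyl group.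

Step 11
Reactants: 16 hexamer trialdehyde
Product: 18 trideca-O-methyl hexamer triphenol, via hexamer tris-formate 17 (not isolated)
Conditions: mCPBA (3.3 equiv), NaHCO3, CH2Cl2, 0 °C; Me2S; cold aq. NaHCO3 wash; then K2CO3 (cat.), MeOH, 0 °C, Ar
Reagents that add atoms: 3-chloroperoxybenzoic acid, OOC(=O)c1cccc(Cl)c1
Why: Each formyl group adds the peracid to give a Criegee adduct, from which ring carbon C4 migrates to the peroxide oxygen with loss of 3-chlorobenzoate, forming the C4–O bond as an aryl formate that mild methanolysis converts to the phenol. The closest known reaction type is the Dakin/Baeyer–Villiger oxidation of polymethoxybenzaldehydes, as in the standard preparation of 2,4,6-trimethoxyphenol from its aldehyde. No ring is closed and no stereocentre is created. The selectivity needed is aryl over hydride migration at all three sites, secured by the two ortho methoxy groups and the para aryloxy group on each migrating ring; the three aldehydes sit in closely similar environments, so one set of conditions should serve all. Preference for the aldehydes over the electron-rich rings A, C and E rests on fast carbonyl addition at 0 °C with only a slight excess of buffered peracid. The new phenols stay masked as formates until dimethyl sulfide has destroyed the oxidant, which guards them against quinone formation.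

Step 12
Reactants: 18 trideca-O-methyl hexamer triphenol
Product: 19 target hexamer with sixteen free hydroxyls (CNP0218077.0)
Conditions: BBr3 (excess), CH2Cl2, −78 °C to rt, Ar; MeOH quench, repeated evaporation from MeOH
Reagents that add atoms: none
Why: Lewis-acid ether cleavage; bromide attacks the methyl carbon of each boron-complexed aryl methyl ether, whereas the five diaryl ethers offer no sp3 carbon and should survive.

**Compound list**

1 | 4-fluoro-2,6-dimethoxybenzaldehyde | COc1cc(F)cc(OC)c1C=O | starting material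
2 | 3-bromo-4-fluoro-2,6-dimethoxybenzaldehyde | COc1cc(F)c(Br)c(OC)c1C=O | intermediate
3 | 4-fluoro-2,6-dimethoxy-3-(4,4,5,5-tetramethyl-1,3,2-dioxaborolan-2-yl)benzaldehyde (not isolated) | COc1cc(F)c(B2OC(C)(C)C(C)(C)O2)c(OC)c1C=O | intermediate
4 | 4-fluoro-3-hydroxy-2,6-dimethoxybenzaldehyde | COc1cc(F)c(O)c(OC)c1C=O | intermediate
5 | 4-bromo-2,6-dimethoxyphenol | COc1cc(Br)cc(OC)c1O | starting material
6 | 5-bromo-1,3-dimethoxy-2-(prop-2-en-1-yloxy)benzene | C=CCOc1c(OC)cc(Br)cc1OC | intermediate
7 | [3,5-dimethoxy-4-(prop-2-en-1-yloxy)phenyl]lithium (not isolated) | [Li]c1cc(OC)c(OCC=C)c(OC)c1 | intermediate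
8 | lithium [3,5-dimethoxy-4-(prop-2-en-1-yloxy)phenyl]tri(propan-2-yloxy)borate (not isolated) | [Li+].CC(C)O[B-](OC(C)C)(OC(C)C)c1cc(OC)c(OCC=C)c(OC)c1 | intermediate
9 | [3,5-dimethoxy-4-(prop-2-en-1-yloxy)phenyl]boronic acid | OB(O)c1cc(OC)c(OCC=C)c(OC)c1 | intermediate
10 | 3-[3,5-dimethoxy-4-(prop-2-en-1-yloxy)phenoxy]-4-fluoro-2,6-dimethoxybenzaldehyde (two-ring fluoride, source of rings B+C and D+E) | COc1cc(F)c(Oc2cc(OC)c(OCC=C)c(OC)c2)c(OC)c1C=O | intermediate
11 | 2,4,6-trimethoxyphenol | COc1cc(OC)c(O)c(OC)c1 | starting material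
12 | trimer aldehyde allyl ether: 2,6-dimethoxy-3-[3,5-dimethoxy-4-(prop-2-en-1-yloxy)phenoxy]-4-(2,4,6-trimethoxyphenoxy)benzaldehyde | COc1cc(OC)c(Oc2cc(OC)c(C=O)c(OC)c2Oc2cc(OC)c(OCC=C)c(OC)c2)c(OC)c1 | intermediate
13 | trimer aldehyde phenol: 3-(4-hydroxy-3,5-dimethoxyphenoxy)-2,6-dimethoxy-4-(2,4,6-trimethoxyphenoxy)benzaldehyde | COc1cc(OC)c(Oc2cc(OC)c(C=O)c(OC)c2Oc2cc(OC)c(O)c(OC)c2)c(OC)c1 | intermediate
14 | pentamer dialdehyde allyl ether: 13 with its ring C oxygen bonded to C4 of the benzaldehyde ring of 10 in place of fluorine; formyl on rings B and D, allyl ether on ring E | COc1cc(OC)c(Oc2cc(OC)c(C=O)c(OC)c2Oc2cc(OC)c(Oc3cc(OC)c(C=O)c(OC)c3Oc3cc(OC)c(OCC=C)c(OC)c3)c(OC)c2)c(OC)c1 | intermediate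
15 | pentamer dialdehyde phenol: 14 with the ring E allyl ether replaced by a free hydroxyl | COc1cc(OC)c(Oc2cc(OC)c(C=O)c(OC)c2Oc2cc(OC)c(Oc3cc(OC)c(C=O)c(OC)c3Oc3cc(OC)c(O)c(OC)c3)c(OC)c2)c(OC)c1 | intermediate
16 | hexamer trialdehyde: 15 with its ring E oxygen bonded to C4 of a 2,6-dimethoxybenzaldehyde ring (ring F); formyl at C4 of rings B, D and F | COc1cc(OC)c(Oc2cc(OC)c(C=O)c(OC)c2Oc2cc(OC)c(Oc3cc(OC)c(C=O)c(OC)c3Oc3cc(OC)c(Oc4cc(OC)c(C=O)c(OC)c4)c(OC)c3)c(OC)c2)c(OC)c1 | intermediate
17 | hexamer tris-formate: 16 with each formyl group replaced by a formyloxy group (not isolated) | COc1cc(OC)c(Oc2cc(OC)c(OC=O)c(OC)c2Oc2cc(OC)c(Oc3cc(OC)c(OC=O)c(OC)c3Oc3cc(OC)c(Oc4cc(OC)c(OC=O)c(OC)c4)c(OC)c3)c(OC)c2)c(OC)c1 | intermediate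
18 | trideca-O-methyl hexamer triphenol: 16 with each formyl group replaced by hydroxyl | COc1cc(OC)c(Oc2cc(OC)c(O)c(OC)c2Oc2cc(OC)c(Oc3cc(OC)c(O)c(OC)c3Oc3cc(OC)c(Oc4cc(OC)c(O)c(OC)c4)c(OC)c3)c(OC)c2)c(OC)c1 | intermediate
19 | CNP0218077.0, hexamer with sixteen free hydroxyls (achiral) | Oc1cc(O)c(Oc2cc(O)c(O)c(O)c2Oc2cc(O)c(Oc3cc(O)c(O)c(O)c3Oc3cc(O)c(Oc4cc(O)c(O)c(O)c4)c(O)c3)c(O)c2)c(O)c1 | target

**Totals**

Total step count: 12.
Longest linear sequence: 10 steps (1 → 2 → 4 → 10 → 12 → 13 → 14 → 15 → 16 → 18 → 19; the branch 5 → 6 → 9 → 10 onward is equally long).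

**Steps most likely to fail**

1. Step 11. The peracid may also oxidise the electron-rich rings, a phenol may be liberated while oxidant is still present and go on to a quinone, or one of the three sites may lag and give mixtures that are hard to separate. The fallback spreads the oxygenation over two smaller operations and sets out from 14. Buffered mCPBA (2.2 equiv, 0 °C), which should attack the monosubstituted allyl alkene far more slowly than the aldehydes, would give the pentamer bis-formate allyl ether F1. After quenching and methanolysis this would give the pentamer diphenol allyl ether F2. Methyl iodide and K2CO3 would cap both hydroxyls as the trideca-O-methyl pentamer allyl ether F3, so that no free phenol meets oxidant again. Pd(0)/morpholine would release the trideca-O-methyl pentamer phenol F4, and substitution on 1 would give the hexamer monoaldehyde F5. A single Dakin oxidation would lead through the hexamer mono-formate F6 to the pentadeca-O-methyl hexamer monophenol F7. Boron tribromide would then cleave its fifteen methyl ethers, and the fallback comes back to the route at 19.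

2. Step 12. Cleavage of the thirteen methyl ethers may stop short at the hindered positions, and the free polyphenol with three pyrogallol units may oxidise in air during isolation. The fallback sets out from 18. The crude demethylation product would be acetylated at once (Ac2O, pyridine) to the hexadecaacetate F8, which is stable, can be chromatographed on silica and can be separated from incompletely demethylated material. Acid methanolysis under argon (HCl generated from acetyl chloride in MeOH) would then release the polyphenol with only volatile co-products, and the fallback comes back to the route at 19.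

3. Step 8. Substitution may be sluggish because the phenoxide is flanked by two methoxy groups and the fluoride carries an ortho aryloxy group; at forcing temperature, aryloxides already para to a formyl group may exchange and scramble chain lengths. The fallback changes the order of bond formation on ring D and sets out from 13. Substitution on the smaller and more activated bromofluoride 2 would give the tetramer bromide F9. Miyaura borylation would give the tetramer pinacol boronate F10, and peroxide oxidation the tetramer phenol F11. Chan–Lam coupling of F11 with boronic acid 9 would form the ring D–ring E ether, and the fallback comes back to the route at 14.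

**Further compounds**

F1 | step 11 | pentamer bis-formate allyl ether | COc1cc(OC)c(Oc2cc(OC)c(OC=O)c(OC)c2Oc2cc(OC)c(Oc3cc(OC)c(OC=O)c(OC)c3Oc3cc(OC)c(OCC=C)c(OC)c3)c(OC)c2)c(OC)c1
F2 | step 11 | pentamer diphenol allyl ether | COc1cc(OC)c(Oc2cc(OC)c(O)c(OC)c2Oc2cc(OC)c(Oc3cc(OC)c(O)c(OC)c3Oc3cc(OC)c(OCC=C)c(OC)c3)c(OC)c2)c(OC)c1
F3 | step 11 | trideca-O-methyl pentamer allyl ether | COc1cc(OC)c(Oc2cc(OC)c(OC)c(OC)c2Oc2cc(OC)c(Oc3cc(OC)c(OC)c(OC)c3Oc3cc(OC)c(OCC=C)c(OC)c3)c(OC)c2)c(OC)c1
F4 | step 11 | trideca-O-methyl pentamer phenol | COc1cc(OC)c(Oc2cc(OC)c(OC)c(OC)c2Oc2cc(OC)c(Oc3cc(OC)c(OC)c(OC)c3Oc3cc(OC)c(O)c(OC)c3)c(OC)c2)c(OC)c1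
F5 | step 11 | pentadeca-O-methyl hexamer monoaldehyde (formyl on ring F) | COc1cc(OC)c(Oc2cc(OC)c(OC)c(OC)c2Oc2cc(OC)c(Oc3cc(OC)c(OC)c(OC)c3Oc3cc(OC)c(Oc4cc(OC)c(C=O)c(OC)c4)c(OC)c3)c(OC)c2)c(OC)c1
F6 | step 11 | pentadeca-O-methyl hexamer mono-formate | COc1cc(OC)c(Oc2cc(OC)c(OC)c(OC)c2Oc2cc(OC)c(Oc3cc(OC)c(OC)c(OC)c3Oc3cc(OC)c(Oc4cc(OC)c(OC=O)c(OC)c4)c(OC)c3)c(OC)c2)c(OC)c1
F7 | step 11 | pentadeca-O-methyl hexamer monophenol | COc1cc(OC)c(Oc2cc(OC)c(OC)c(OC)c2Oc2cc(OC)c(Oc3cc(OC)c(OC)c(OC)c3Oc3cc(OC)c(Oc4cc(OC)c(O)c(OC)c4)c(OC)c3)c(OC)c2)c(OC)c1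
F8 | step 12 | hexadecaacetate of 19 | CC(=O)Oc1cc(OC(C)=O)c(Oc2cc(OC(C)=O)c(OC(C)=O)c(OC(C)=O)c2Oc2cc(OC(C)=O)c(Oc3cc(OC(C)=O)c(OC(C)=O)c(OC(C)=O)c3Oc3cc(OC(C)=O)c(Oc4cc(OC(C)=O)c(OC(C)=O)c(OC(C)=O)c4)c(OC(C)=O)c3)c(OC(C)=O)c2)c(OC(C)=O)c1
F9 | step 8 | tetramer bromide (rings A–D, bromine at C6 of ring D) | COc1cc(OC)c(Oc2cc(OC)c(C=O)c(OC)c2Oc2cc(OC)c(Oc3cc(OC)c(C=O)c(OC)c3Br)c(OC)c2)c(OC)c1
F10 | step 8 | tetramer pinacol boronate | COc1cc(OC)c(Oc2cc(OC)c(C=O)c(OC)c2Oc2cc(OC)c(Oc3cc(OC)c(C=O)c(OC)c3B4OC(C)(C)C(C)(C)O4)c(OC)c2)c(OC)c1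
F11 | step 8 | tetramer phenol (hydroxyl at C6 of ring D) | COc1cc(OC)c(Oc2cc(OC)c(C=O)c(OC)c2Oc2cc(OC)c(Oc3cc(OC)c(C=O)c(OC)c3O)c(OC)c2)c(OC)c1
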